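We follow south-east, and we time it in uptake half-times rather than in hours.

| flask | substrate | reagent | temperature | remark | time |
|---|---|---|---|---|---|
| dusk | 0.20 M | 2 equiv | 10 °C | run made earlier |  |
| midnight | 0.45 M | 2 equiv | 40 °C | run made earlier |  |
| east | 0.30 M | 2.00 equiv |  | at 15 °C until 12 h, from then on at 65 °C | 25 h |
| south-west | 0.30 M | 2.00 equiv | 65 °C |  | 25 h |
| south-east | 0.30 M | 2.00 equiv | 40 °C |  | 25 h |
| north-west | 0.30 M | 2.00 equiv | 15 °C |  | 25 h |

| run | time / h | target / % | substrate / % |
|---|---|---|---|
| dusk | 96.0 | 13 | 17 |
| dusk | 192 | 24 | 5 |
| dusk | 288 | 36 | 6 |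
| dusk | 360 | 45 | 6 |
| midnight | 6.00 | 29 | 16 |
| midnight | 15.0 | 46 | 7 |
| midnight | 30.0 | 50 | 6 |
| midnight | 96.0 | 32 | 0 |

(readings scatter by 1.5 percentage points)

* the best flask by amount of target, in percent of the substrate charged; "all alike" if 1.5 percentage points covers them all (east / south-west / south-east / north-west / all alike)
* amount of target at the end, in percent of the substrate charged, east
* amount of target at the end, in percent of the substrate charged, south-west
* amount of target at the end, in percent of the substrate charged, south-east
* amount of target at the end, in percent of the substrate charged, north-west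

- the numbers in the tables scatter by 1.5 percentage points (one standard deviation)
- candidate steps: substrate + reagent -> intermediate + released group; intermediate <-> target; intermediate <-> isomer of the product; 2 reagent -> self-condensation product; target -> over-reaction product; reagent -> decomposition product

The midnight substrate does not fall first-order: 16% at 6.00 h would become 1.02% at 15.0 h, but the reading there is 7%. The first two readings follow a hyperbola instead, remaining fraction = 1/(1 + time/half-time), which is what a second-order step gives when its partner falls in proportion. Here that partner would be the reagent, which self-condensation also spends. The first reading gives 1.14 h for the uptake half-time, the time in which half of the substrate goes at fixed equivalents and temperature, and the second reading gives 1.13 h. This half-time scales inversely with concentration, so south-east, also at 40 °C, has 1.71 h.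

So on this count the south-east substrate starts by losing 0.585 h⁻¹ of its charge and is halved at 1.71 h. It bends near 5.13 h, where a quarter remains, and after 14.6 half-times, at 25 h, it stands at 6.42%. Target lags behind this curve: midnight held 29% at 6.00 h, then 46% at 15.0 h and 50% at 30.0 h. In uptake, the end of south-east matches midnight at 16.7 h, while its first-order steps have had 25 h, so we place it between those last two readings, at 48.0%. Midnight's later fall to 32% at 96.0 h reads as an apparent half-life of 103 h, a loss that is not small over 25 h, but the two readings we placed south-east between already contain it, so we take nothing further off.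

The forecast names south-east, with 46% there (41% to 51%), below our figure, and 13%, 6% and 4% for east, south-west and north-west. Its ground for south-east: “conversion is nearly complete at 25 h, about 46%”.

South-east gives 50.8%, more than east at 5.60%, south-west at 1.52% and north-west at 5.16%.

    substrate + reagent → intermediate + released group (k = 1.00 M⁻¹ h⁻¹, Ea = 58.0 kJ mol⁻¹)
    intermediate ⇌ target (K = 2.20, k = 0.110 h⁻¹, Ea = 96.0 kJ mol⁻¹, ΔH = −26.0 kJ mol⁻¹)
    intermediate ⇌ isomer of the product (K = 3.10, k = 0.00220 h⁻¹, Ea = 112 kJ mol⁻¹, ΔH = −42.0 kJ mol⁻¹)
    2 reagent → self-condensation product (k = 0.250 M⁻¹ h⁻¹, Ea = 69.0 kJ mol⁻¹)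
    target → over-reaction product (k = 0.0130 h⁻¹, Ea = 116 kJ mol⁻¹)
    reagent → decomposition product (k = 1.10 × 10⁻⁴ h⁻¹, Ea = 127 kJ mol⁻¹)
    (constants at 40 °C)

Our count for south-east gave 6.42% substrate; the flask holds 6.26%, with 6.23% of the reagent's own charge. At the start of south-east, uptake and self-condensation use reagent at a ratio of 1.0. Now cut the substrate to 0.075 M, with equivalents, temperature and time held. The half-time becomes 6.86 h, and counting 25 h leaves 21.5%. That neighbouring flask ends with 21% substrate and 41.5% target.

The data are simulated for substances that don't exist; scatter was added.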